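The chroman is cut at C3–C4 of the dihydropyran ring (ring B). Because C3 and C4 are bare methylenes, that bond can be made as a C3=C4 alkene by ring-closing metathesis and then saturated, while O1–C2 with the only stereocentre is bought intact as (R)-linalool. In one operation the ruthenium-catalysed metathesis closes ring B onto the aromatic ring A and forms the C3=C4 bond of a 2H-chromene. Its precursor is an aryl (R)-linalyl ether whose arene carries a vinyl group ortho to the ether oxygen, flanked on the other side by the C8 methyl, with the methoxy group para. The E,Z-dienoic acid chain is then grown from the prenyl terminus.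

Key step: step 4

Assumption: (R)-(−)-linalool of high enantiomeric purity is purchased; C2 is never touched after step 2, so the target should inherit that purity (the C2 descriptor reads S in compounds 11 to 15 only because the oxygenated side chain outranks C3 there, nothing changes in space).

Step 1
Reactants: 1 4-fluoro-3-methylanisole
Product: 4 2-fluoro-5-methoxy-3-methylbenzaldehyde, via aryllithium 2 (not isolated), via lithium hemiaminal alkoxide 3 (not isolated)
Conditions: n-BuLi, PMDTA, THF, −78 °C; then DMF, −78 → 0 °C; aq. NH4Cl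
Reagents that add atoms: N,N-dimethylformamide, CN(C)C=O
Why: Directed ortho-metalation followed by formylation: fluorine is the strongest acidifying ortho-director on ring A and PMDTA-solvated butyllithium should deprotonate by acidity at the C–H next to fluorine (also meta to the methoxy group) and not by coordination to the methoxy oxygen, the low temperature keeping the ortho-fluoroaryllithium from losing LiF before DMF intercepts it.

Step 2
Reactants: 4 2-fluoro-5-methoxy-3-methylbenzaldehyde; 5 (R)-linalool
Product: 7 2-{[(3R)-3,7-dimethylocta-1,6-dien-3-yl]oxy}-5-methoxy-3-methylbenzaldehyde, via potassium alkoxide 6 (not isolated)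
Conditions: 5, KH, THF, 0 °C; then 4, 18-crown-6, THF, 0 °C → rt
Reagents that add atoms: none
Why: Nucleophilic aromatic substitution by addition–elimination through a Meisenheimer adduct: the ortho-formyl group stabilises the adduct, fluoride is the best leaving group for this mechanism, the tertiary alkoxide has no carbinol hydrogen to reduce the aldehyde and adds to it only reversibly, and since only the O–H bond of linalool is broken the (R) configuration is carried over unchanged.

Step 3
Reactants: 7 2-{[(3R)-3,7-dimethylocta-1,6-dien-3-yl]oxy}-5-methoxy-3-methylbenzaldehyde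
Product: 8 2-{[(3R)-3,7-dimethylocta-1,6-dien-3-yl]oxy}-5-methoxy-1-methyl-3-vinylbenzene
Conditions: Ph3PCH3Br, KOt-Bu, THF, 0 °C → rt
Reagents that add atoms: methyltriphenylphosphonium bromide, C[P+](c1ccccc1)(c1ccccc1)c1ccccc1.[Br-]
Why: Wittig methylenation with the non-stabilised ylide, which should convert the aryl aldehyde into the styrene under basic conditions that leave the acid-sensitive tertiary allylic aryl ether and the other two alkenes untouched.

Step 4
Reactants: 8 2-{[(3R)-3,7-dimethylocta-1,6-dien-3-yl]oxy}-5-methoxy-1-methyl-3-vinylbenzene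
Product: 9 (2R)-6-methoxy-2,8-dimethyl-2-(4-methylpent-3-en-1-yl)-2H-chromene
Conditions: second-generation Grubbs catalyst RuCl2(=CHPh)(H2IMes)(PCy3) (5 mol%), CH2Cl2 (5 mM), 40 °C, argon sparge
Reagents that add atoms: none
Why: Ring-closing olefin metathesis: the ruthenium alkylidene should first exchange onto the unhindered, monosubstituted styrenyl alkene to give an ortho-alkoxybenzylidene, which adds across the vinyl group on the fully substituted ether carbon in a [2+2] step to a ruthenacyclobutane and then cycloreverts, releasing ethylene. The closest known reaction type is the metathesis closure of 2-vinylaryl allyl ethers to 2H-chromenes. Ring B is closed as a six-membered ring by joining the two internal alkene carbons (C4 from the styrene, C3 from the linalyl vinyl group), and the ring forces the new C3=C4 alkene to be cis. No stereocentre is formed; C2 lies outside the reacting bonds and keeps the configuration of linalool. The selectivity needed is chemoselectivity against closure of the linalyl vinyl group onto the trisubstituted alkene (a cyclopentene with loss of 2-methylpropene) and against intermolecular stilbene formation. The substrate secures the first by loading the catalyst at the styrene much faster than at the neopentyl-type vinyl group, by the low reactivity of the trisubstituted alkene and by the ortho placement and geminal substitution at C2 that favour six-ring closure, while high dilution and removal of ethylene cover the second.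

Step 5
Reactants: 9 (2R)-6-methoxy-2,8-dimethyl-2-(4-methylpent-3-en-1-yl)-2H-chromene
Product: 10 (2R)-6-methoxy-2,8-dimethyl-2-(4-methylpent-3-en-1-yl)-3,4-dihydro-2H-chromene
Conditions: TsNHNH2, NaOAc, DME/H2O, reflux
Reagents that add atoms: none
Why: Diimide reduction (concerted syn transfer of two hydrogens from HN=NH generated in the flask), which is highly sensitive to alkene substitution and should therefore saturate the conjugated cis-disubstituted C3=C4 alkene well before the trisubstituted side-chain alkene, without any risk of hydrogenolysis of the allylic C2–O1 bond.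

Step 6
Reactants: 10 (2R)-6-methoxy-2,8-dimethyl-2-(4-methylpent-3-en-1-yl)-3,4-dihydro-2H-chromene
Product: 11 (2S)-2-[2-(3,3-dimethyloxiran-2-yl)ethyl]-6-methoxy-2,8-dimethyl-3,4-dihydro-2H-chromene (both oxirane epimers)
Conditions: mCPBA, NaHCO3, CH2Cl2, 0 °C
Reagents that add atoms: 3-chloroperoxybenzoic acid, OOC(=O)c1cccc(Cl)c1
Why: Prilezhaev epoxidation of the only remaining alkene, an electron-rich trisubstituted one, under bicarbonate buffer; the new oxirane stereocentre is formed without control as both epimers, which is harmless because that carbon becomes sp2 again in step 8.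

Step 7
Reactants: 11 (2S)-2-[2-(3,3-dimethyloxiran-2-yl)ethyl]-6-methoxy-2,8-dimethyl-3,4-dihydro-2H-chromene
Product: 13 5-[(2S)-6-methoxy-2,8-dimethyl-3,4-dihydro-2H-chromen-2-yl]-2-methylpent-1-en-3-ol (both carbinol epimers), via aluminium alkoxide 12 (not isolated)
Conditions: Al(Oi-Pr)3, toluene, 110 °C; then aq. potassium sodium tartrate
Reagents that add atoms: none
Why: Aluminium-alkoxide-promoted isomerisation of a trisubstituted epoxide to an allylic alcohol: the Lewis acid weakens the C–O bond at the tertiary carbon and an isopropoxide oxygen removes a proton from an adjacent methyl group through a cyclic transition state, which should give the isopropenyl carbinol, both epimers of which are carried on together.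

Step 8
Reactants: 13 5-[(2S)-6-methoxy-2,8-dimethyl-3,4-dihydro-2H-chromen-2-yl]-2-methylpent-1-en-3-ol
Product: 16 ethyl (4E)-7-[(2R)-6-methoxy-2,8-dimethyl-3,4-dihydro-2H-chromen-2-yl]-4-methylhept-4-enoate, via mixed orthoester 14 (not isolated), via ketene acetal 15 (not isolated)
Conditions: MeC(OEt)3, EtCO2H (cat.), 140 °C, EtOH distilled off
Reagents that add atoms: triethyl orthoacetate, CC(OCC)(OCC)OCC
Why: Johnson–Claisen rearrangement: acid-catalysed exchange and loss of ethanol give the allyl ketene acetal, whose [3,3]-sigmatropic shift through a chair transition state places the chromanylethyl substituent equatorial (axial it would clash with the ethoxy group), so both carbinol epimers should converge on the E-trisubstituted alkene while the chain grows by two carbons.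

Step 9
Reactants: 16 ethyl (4E)-7-[(2R)-6-methoxy-2,8-dimethyl-3,4-dihydro-2H-chromen-2-yl]-4-methylhept-4-enoate
Product: 18 (4E)-7-[(2R)-6-methoxy-2,8-dimethyl-3,4-dihydro-2H-chromen-2-yl]-4-methylhept-4-enal, via aluminium hemiacetal 17 (not isolated)
Conditions: i-Bu2AlH, CH2Cl2, −78 °C; then MeOH, aq. potassium sodium tartrate
Reagents that add atoms: none
Why: Partial reduction of an ester with one equivalent of i-Bu2AlH at −78 °C, where the tetrahedral adduct is stable and should release the aldehyde only on aqueous work-up; the isolated trisubstituted alkene and the aryl ethers are inert.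

Step 10
Reactants: 18 (4E)-7-[(2R)-6-methoxy-2,8-dimethyl-3,4-dihydro-2H-chromen-2-yl]-4-methylhept-4-enal
Product: 19 methyl (2Z,6E)-9-[(2R)-6-methoxy-2,8-dimethyl-3,4-dihydro-2H-chromen-2-yl]-2,6-dimethylnona-2,6-dienoate
Conditions: (CF3CH2O)2P(O)CH(Me)CO2Me, KN(SiMe3)2, 18-crown-6, THF, −78 °C
Reagents that add atoms: methyl 2-[bis(2,2,2-trifluoroethoxy)phosphoryl]propanoate, COC(=O)C(C)P(=O)(OCC(F)(F)F)OCC(F)(F)F
Why: Still–Gennari variant of the Horner–Wadsworth–Emmons olefination: with the electron-poor trifluoroethyl phosphonate and a crown-ether-separated potassium ion the kinetic adduct should eliminate faster than it equilibrates, placing the aldehyde-derived chain cis to the ester and so giving the Z-configured 2-methyl enoate, while the existing 6E alkene is not involved.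

Step 11
Reactants: 19 methyl (2Z,6E)-9-[(2R)-6-methoxy-2,8-dimethyl-3,4-dihydro-2H-chromen-2-yl]-2,6-dimethylnona-2,6-dienoate
Product: 21 (2Z,6E)-9-[(2R)-6-methoxy-2,8-dimethyl-3,4-dihydro-2H-chromen-2-yl]-2,6-dimethylnona-2,6-dienoic acid, via lithium carboxylate 20 (not isolated)
Conditions: LiOH·H2O, THF/MeOH/H2O, rt → 40 °C; then 1 M HCl, 0 °C
Reagents that add atoms: lithium hydroxide, [Li+].[OH-]
Why: Saponification by acyl–oxygen cleavage: hydroxide attacks the ester carbonyl and not the β-carbon of the hindered trisubstituted enoate, and the carboxylate formed is inert to base, so the 2Z geometry should survive the mild conditions and the brief cold acidification.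

Compound list
1 | 4-fluoro-3-methylanisole | COc1ccc(F)c(C)c1 | starting material
2 | (2-fluoro-5-methoxy-3-methylphenyl)lithium (formed in the flask) | COc1cc(C)c(F)c([Li])c1 | intermediate
3 | lithium (dimethylamino)(2-fluoro-5-methoxy-3-methylphenyl)methanolate (formed in the flask) | COc1cc(C)c(F)c(C([O-])N(C)C)c1.[Li+] | intermediate
4 | 2-fluoro-5-methoxy-3-methylbenzaldehyde | COc1cc(C)c(F)c(C=O)c1 | intermediate
5 | (R)-linalool, (3R)-3,7-dimethylocta-1,6-dien-3-ol | C=C[C@](C)(O)CCC=C(C)C | starting material
6 | potassium (3R)-3,7-dimethylocta-1,6-dien-3-olate (formed in the flask) | C=C[C@](C)([O-])CCC=C(C)C.[K+] | intermediate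
7 | 2-{[(3R)-3,7-dimethylocta-1,6-dien-3-yl]oxy}-5-methoxy-3-methylbenzaldehyde | COc1cc(C)c(O[C@@](C)(C=C)CCC=C(C)C)c(C=O)c1 | intermediate
8 | 2-{[(3R)-3,7-dimethylocta-1,6-dien-3-yl]oxy}-5-methoxy-1-methyl-3-vinylbenzene | COc1cc(C)c(O[C@@](C)(C=C)CCC=C(C)C)c(C=C)c1 | intermediate
9 | (2R)-6-methoxy-2,8-dimethyl-2-(4-methylpent-3-en-1-yl)-2H-chromene | COc1cc(C)c2c(c1)C=C[C@@](C)(CCC=C(C)C)O2 | intermediate
10 | (2R)-6-methoxy-2,8-dimethyl-2-(4-methylpent-3-en-1-yl)-3,4-dihydro-2H-chromene | COc1cc(C)c2c(c1)CC[C@@](C)(CCC=C(C)C)O2 | intermediate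
11 | (2S)-2-[2-(3,3-dimethyloxiran-2-yl)ethyl]-6-methoxy-2,8-dimethyl-3,4-dihydro-2H-chromene, both oxirane epimers | COc1cc(C)c2c(c1)CC[C@@](C)(CCC1OC1(C)C)O2 | intermediate
12 | diisopropoxyaluminium alkoxide of 13 (formed in the flask) | COc1cc(C)c2c(c1)CC[C@@](C)(CCC(O[Al](OC(C)C)OC(C)C)C(C)=C)O2 | intermediate
13 | 5-[(2S)-6-methoxy-2,8-dimethyl-3,4-dihydro-2H-chromen-2-yl]-2-methylpent-1-en-3-ol, both carbinol epimers | COc1cc(C)c2c(c1)CC[C@@](C)(CCC(O)C(C)=C)O2 | intermediate
14 | diethyl 5-[(2S)-6-methoxy-2,8-dimethyl-3,4-dihydro-2H-chromen-2-yl]-2-methylpent-1-en-3-yl orthoacetate (formed in the flask) | COc1cc(C)c2c(c1)CC[C@@](C)(CCC(OC(C)(OCC)OCC)C(C)=C)O2 | intermediate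
15 | (2S)-2-{3-[(1-ethoxyethenyl)oxy]-4-methylpent-4-en-1-yl}-6-methoxy-2,8-dimethyl-3,4-dihydro-2H-chromene (formed in the flask) | COc1cc(C)c2c(c1)CC[C@@](C)(CCC(OC(=C)OCC)C(C)=C)O2 | intermediate
16 | ethyl (4E)-7-[(2R)-6-methoxy-2,8-dimethyl-3,4-dihydro-2H-chromen-2-yl]-4-methylhept-4-enoate | COc1cc(C)c2c(c1)CC[C@@](C)(CC/C=C(\C)CCC(=O)OCC)O2 | intermediate
17 | diisobutylaluminium 1-ethoxy hemiacetal of 18, tetrahedral adduct of 16 (formed in the flask) | COc1cc(C)c2c(c1)CC[C@@](C)(CC/C=C(\C)CCC(OCC)O[Al](CC(C)C)CC(C)C)O2 | intermediate
18 | (4E)-7-[(2R)-6-methoxy-2,8-dimethyl-3,4-dihydro-2H-chromen-2-yl]-4-methylhept-4-enal | COc1cc(C)c2c(c1)CC[C@@](C)(CC/C=C(\C)CCC=O)O2 | intermediate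
19 | methyl (2Z,6E)-9-[(2R)-6-methoxy-2,8-dimethyl-3,4-dihydro-2H-chromen-2-yl]-2,6-dimethylnona-2,6-dienoate | COc1cc(C)c2c(c1)CC[C@@](C)(CC/C=C(\C)CC/C=C(/C)C(=O)OC)O2 | intermediate
20 | lithium (2Z,6E)-9-[(2R)-6-methoxy-2,8-dimethyl-3,4-dihydro-2H-chromen-2-yl]-2,6-dimethylnona-2,6-dienoate (formed in the flask) | COc1cc(C)c2c(c1)CC[C@@](C)(CC/C=C(\C)CC/C=C(/C)C(=O)[O-])O2.[Li+] | intermediate
21 | (2Z,6E)-9-[(2R)-6-methoxy-2,8-dimethyl-3,4-dihydro-2H-chromen-2-yl]-2,6-dimethylnona-2,6-dienoic acid | COc1cc(C)c2c(c1)CC[C@@](C)(CC/C=C(\C)CC/C=C(/C)C(=O)O)O2 | target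

Total step count: 11. Longest linear sequence: 11 steps (1 to 21); (R)-linalool 5 enters at step 2.

Steps most likely to fail

Step 2. The bulky tertiary alkoxide must add to a ring carbon that is flanked by two ortho substituents and deactivated by the para methoxy group. Substitution may therefore be slower than reversible attack on the formyl group and base-induced degradation of the aldehyde, and may stall. The fallback changes the activating group to a nitrile, which is smaller, is not attacked productively by the alkoxide and tolerates forcing conditions. It sets out from 4. One-pot oximation and dehydration (NH2OH·HCl, HCO2Na, HCO2H, reflux) should give 2-fluoro-5-methoxy-3-methylbenzonitrile F1. Substitution by potassium alkoxide 6 (KH, THF, then DMSO, rt → 60 °C) should give 2-{[(3R)-3,7-dimethylocta-1,6-dien-3-yl]oxy}-5-methoxy-3-methylbenzonitrile F2. Reduction with i-Bu2AlH (toluene, −78 °C) and buffered hydrolysis of the aldimine should return aldehyde 7, where the route resumes at step 3.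

Step 4. The catalyst may load at the linalyl vinyl group and close onto the trisubstituted alkene with loss of 2-methylpropene, giving a cyclopentenyl aryl ether and destroying the chain that is needed later. The fallback masks that alkene as the epoxide it is to become anyway. It sets out from 8. Buffered mCPBA (1 equiv, NaHCO3, CH2Cl2, −20 °C) should epoxidise the trisubstituted alkene, which is far more nucleophilic than the styrene or the vinyl group, to give 3-[(3R)-3-(2-ethenyl-4-methoxy-6-methylphenoxy)-3-methylpent-4-en-1-yl]-2,2-dimethyloxirane F3. Metathesis under the conditions of step 4, now with only one possible closure, should give (2R)-2-[2-(3,3-dimethyloxiran-2-yl)ethyl]-6-methoxy-2,8-dimethyl-2H-chromene F4. Diimide generated under basic conditions (2-nitrobenzenesulfonyl hydrazide, Et3N, CH2Cl2, rt) should then saturate C3=C4 and deliver epoxide 11, where the route resumes at step 7. The step count is unchanged, and the chemoselectivity demand of step 5 disappears as well.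

Step 7. The Lewis acid may divert the epoxide into a hydride shift to the isopropyl ketone or into proton loss from the chain methylene (tertiary allylic alcohol), or conversion may stay incomplete at the temperature required. The fallback functionalises the prenyl terminus without transposition. It sets out from 10. Allylic oxidation with SeO2 (cat.) and t-BuOOH in CH2Cl2, followed by NaBH4 to return any enal, should give the E-configured alcohol (2E)-5-[(2R)-6-methoxy-2,8-dimethyl-3,4-dihydro-2H-chromen-2-yl]-2-methylpent-2-en-1-ol F5. CBr4 and PPh3 (CH2Cl2, 0 °C) should convert it into (2R)-2-[(3E)-5-bromo-4-methylpent-3-en-1-yl]-6-methoxy-2,8-dimethyl-3,4-dihydro-2H-chromene F6. Displacement of the primary allylic bromide by the lithium enolate of ethyl acetate (LiN(i-Pr)2, EtOAc, THF, −78 °C) should give ester 16, where the route resumes at step 9.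

Further compounds
F1 | step 2 | 2-fluoro-5-methoxy-3-methylbenzonitrile | COc1cc(C)c(F)c(C#N)c1
F2 | step 2 | 2-{[(3R)-3,7-dimethylocta-1,6-dien-3-yl]oxy}-5-methoxy-3-methylbenzonitrile | COc1cc(C)c(O[C@@](C)(C=C)CCC=C(C)C)c(C#N)c1
F3 | step 4 | 3-[(3R)-3-(2-ethenyl-4-methoxy-6-methylphenoxy)-3-methylpent-4-en-1-yl]-2,2-dimethyloxirane, both oxirane epimers | COc1cc(C)c(O[C@@](C)(C=C)CCC2OC2(C)C)c(C=C)c1
F4 | step 4 | (2R)-2-[2-(3,3-dimethyloxiran-2-yl)ethyl]-6-methoxy-2,8-dimethyl-2H-chromene, both oxirane epimers | COc1cc(C)c2c(c1)C=C[C@@](C)(CCC1OC1(C)C)O2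
F5 | step 7 | (2E)-5-[(2R)-6-methoxy-2,8-dimethyl-3,4-dihydro-2H-chromen-2-yl]-2-methylpent-2-en-1-ol | COc1cc(C)c2c(c1)CC[C@@](C)(CC/C=C(\C)CO)O2
F6 | step 7 | (2R)-2-[(3E)-5-bromo-4-methylpent-3-en-1-yl]-6-methoxy-2,8-dimethyl-3,4-dihydro-2H-chromene | COc1cc(C)c2c(c1)CC[C@@](C)(CC/C=C(\C)CBr)O2
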